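## Structural features

The target is a phenylcoumaran-type neolignan, a 2,3-dihydrobenzofuran (O1, C2, C3, C3a, C4–C7, C7a). Its benzo ring (ring A) carries a methoxy group at C7 and an (E)-acrylic acid at C5; C2 carries a 4-hydroxy-3,5-dimethoxyphenyl group (ring B) and C3 a hydroxymethyl group. C2 (S) and C3 (R) are adjacent, trans, and the only stereocentres. C2 is a benzylic ether carbon activated by the para oxygen of ring B. It can ionise under acid and, once the phenol is free, can open to a quinone methide under base; either event would scramble C2. The free phenol is oxidation-prone, the cinnamic acid rules out hydrogenolytic deprotection, and the 1,3-related oxygens at C2 and on the C3 side chain must be told apart. The real difficulty is to set the C2/C3 diad in absolute and relative terms and then close the five-membered ring without a cation or quinone methide at C2. The feature used is that O1–C7a is an aryl–oxygen bond of ring A next to the C7 methoxy group. This oxygenation pattern with a para one-carbon substituent is that of a vanillin, so C7a can enter as a sulfonate-activated phenol carbon and O1 as the hydroxyl of an open-chain C2 carbinol. Bond formation at the sp2 carbon C7a leaves both sp3 centres untouched.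

## Logic of the disconnections

22 to 21: the phenolic O–CH2OMe bond and the primary O–CPh3 bond are cut. The phenol has to stay masked through every basic step and the primary oxygen through the ring closure. Both groups are acid-labile, so one operation removes them. The forward step must use acid mild enough not to ionise C2–O1.

21 to 18 and 19: the Cα=Cβ bond of the acrylic acid is cut. This reduces the C5 side chain to a formyl group and lets the E acid form directly, with no ester to hydrolyse later. The forward condensation must run in a buffered medium that spares the trityl and MOM ethers.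

18 to 17: the formyl C=O is returned to two C–OMe bonds. The aldehyde cannot survive enolate, hydride and alkoxide chemistry unmasked. The forward hydrolysis must be selective over trityl and MOM, which is possible because in 17 the acetal carbon is para to O1.

17 to 16: the O1–C7a bond is cut. This opens the bicycle to an acyclic 1,3-diol derivative in which both stereocentres already exist, and turns C7a into a triflate-bearing carbon. The forward step must give C–O reductive elimination ahead of β-hydride elimination and must offer only one free hydroxyl.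

16 to 15: the primary O–CPh3 bond is cut. In 15 both hydroxyls could close a five-membered ring onto C7a, the primary one giving a regioisomeric ring, so it must be blocked by a group that cannot migrate. The forward step must be primary-selective.

15 to 14: the primary carbinol carbon is returned to the acyl level and the C–N bond to the auxiliary is restored. The aldol needs an acyl anchor for stereocontrol. The forward hydride step must spare the triflate and avoid epimerisation or retro-aldol.

14 to 9 and 11: the C2–C3 bond between the two stereocentres is cut. It is the only C–C bond joining two fragments of similar size, and making it as a syn aldol sets both centres at once; syn in the open chain maps onto trans in the ring. The forward step needs a Z enolate, facial control from the auxiliary, and tolerance of the acetal and MOM groups.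

11 to 10: the O–CH2OMe bond is cut, leading to a commercial phenolic aldehyde. The forward step is a simple O-alkylation.

9 to 6 and 7: the N–acyl bond is cut, separating the auxiliary from the ring A arylacetic acid. The forward acylation must avoid strong nucleophiles and strong acid because of the triflate and the acetal.

6 to 4 (through the salt 5): the acid is traced to its ethyl ester. The forward hydrolysis must be faster than hydroxide attack on the triflate.

4 to 3: the aryl–CH2 bond (the future C3a–C3 bond) is cut. The iodine of 3 sits on exactly the ring carbon ortho to the phenol oxygen, so the two-carbon chain arrives in one cross-coupling. The forward step must engage C–I and leave C–OTf alone.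

3 to 2 to 1: the acetal C–O bonds and the aryl O–S bond are cut, in that order. The phenol is sulfonylated first, because a free para-hydroxy aldehyde is a poor acetal partner and its acetal would be very labile. The triflate thus serves first to stabilise the acetal and later as the leaving group.

## Other disconnections considered

Alternative 1: the cut runs through ring A (C3a–C4 and C7–C7a). The dihydrofuran would arrive intact as the trans lactone A1, used as its silyl ketene acetal A2, and four ring A carbons would come from the pyrone A3.
- Forward key step: A2 (electron-rich 2π partner) and A3 (electron-poor diene) would combine in a [4+2] cycloaddition with polarity-matched regiochemistry. Extrusion of CO2 and loss of silanol would then aromatise the new ring to A4.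
- In its favour: both stereocentres sit in a small ring before any arene is built. The substitution pattern of ring A is written into A3. No transition metal or aryl sulfonate has to be carried. Two silyl groups would leave together with fluoride.
- Against it here: after cycloaddition the future C7a carries both the ring oxygen and the silyloxy group, and aromatisation must expel the silanol rather than open the dihydrofuran. The methoxy group makes A3 a less electron-poor diene, so heating is likely. C5 arrives as an ester that needs redox adjustment before two-carbon extension. A1 still needs its own enantioselective synthesis of the same trans diad.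
- Comparison: on structure the two plans are equal, since both leave the stereocentres untouched in the ring-forming event. On mechanism the alternative is the better in having no β-hydride elimination channel and no metal, but it trades this for an elimination-direction problem. On step economy it is expected to be longer.

Alternative 2: the cut is O1–C2. The precursor A5 has a single stereocentre (the future C3), both phenols free and the side chain present as the methyl ester.
- Forward key step: anodic two-electron oxidation of the more electron-rich ring B phenol would give the quinone methide A6. Intramolecular 1,6-addition of the ring A phenol would close the trans ring of A7.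
- In its favour: only one stereocentre has to be prepared, no phenol protection is needed, electrons are the reagent, and one ester hydrolysis finishes the synthesis. On step economy and protecting-group economy this alternative is the better of the two.
- Against it here: oxidation must discriminate between two phenols and an electron-rich cinnamate. The oxidised phenol can be captured by solvent or by the primary hydroxyl. A7 keeps a free ring B phenol and a benzylic hydrogen at C2, so further oxidation of the product is a built-in risk. C2 is created in the closure under substrate control rather than carried through.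
- Comparison: on structure it uses the very lability at C2 that the chosen plan avoids. On mechanism it is a cationic, reversible closure, against a coupling that leaves both centres untouched. On the length of the last stage the two are equal.

Alternative 3: the cut is C3–C3a, reached by ring contraction of the flavanone A8.
- Forward key step: after in situ enolisation, PhI(OAc)2 would attack the alpha carbon and the ring A carbon would migrate from the carbonyl carbon to that carbon. The pyranone would contract, and the former carbonyl carbon would become the C3 methyl ester of A9.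
- In its favour: a compound such as A8 is available in few steps, in principle by catalytic asymmetric conjugate arylation. On the source of chirality (catalytic rather than a stoichiometric auxiliary) it is the better. One step makes the ring, the C3–C3a bond and the C3 substituent, and trans is favoured through the epimerisable ester.
- Against it here: migration of the electron-rich ring B aryl group and dehydrogenation of the pyranone compete, which is why the phenol is acylated. The acidic oxidising medium can reversibly open the pyranone at O1–C2 and erode the only centre made by asymmetric synthesis. After A9 the ester must be reduced without base-induced β-elimination of O1, the bromide turned into the acrylic acid by a Pd(OAc)2-catalysed Heck reaction, and the pivalate removed.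
- Comparison: on structure it exploits the flavonoid-like carbon pattern. On mechanism it is a cationic 1,2-shift with configurational risk, against a stereochemically silent coupling. On step economy it is equal or slightly better.

Key step: step 10

Remarks on the chemistry (design choices and one assumption):
- Stereochemical course: the S auxiliary should give the 2S,3S syn aldol 14. Reduction changes only the CIP priorities at the aryl-bearing carbon, giving the 1S,2R diol. Ring closure with retention gives 2S,3R, the target configuration.
- The phenol is triflated before the aldehyde is acetalised. While the para substituent is the triflate the dimethyl acetal is deactivated toward ionisation; after ring closure it is para to O1 and hydrolyses under very mild acid.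
- The primary oxygen is carried as a trityl ether. Trityl cannot migrate to the neighbouring alkoxide under the coupling conditions, and it leaves in the same acidic operation as the MOM group.
- Assumption: reagents named without a number are commercial.

## Steps

Step 1
Reactants: 1 5-iodovanillin (4-hydroxy-3-iodo-5-methoxybenzaldehyde)
Product: 2 4-formyl-2-iodo-6-methoxyphenyl trifluoromethanesulfonate
Conditions: Tf2O, pyridine, CH2Cl2, 0 °C
Reagents that add atoms: trifluoromethanesulfonic anhydride, O=S(=O)(OS(=O)(=O)C(F)(F)F)C(F)(F)F
Why: O-sulfonylation of an acidic phenol is routine; doing it first removes the para-hydroxyl donation that would make the aldehyde a poor acetal partner, and aldehyde and iodide are inert here.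

Step 2
Reactants: 2 4-formyl-2-iodo-6-methoxyphenyl trifluoromethanesulfonate
Product: 3 4-(dimethoxymethyl)-2-iodo-6-methoxyphenyl trifluoromethanesulfonate
Conditions: HC(OMe)3, MeOH, TsOH·H2O (cat.), 25 °C; then Et3N
Reagents that add atoms: trimethyl orthoformate, COC(OC)OC
Why: Acid-catalysed acetalisation with an orthoformate as water scavenger; the electron-poor aldehyde should acetalise readily, and the para-triflate makes the acetal resistant to ionisation in later steps, while aryl triflate and iodide do not react with acidic methanol.

Step 3
Reactants: 3 4-(dimethoxymethyl)-2-iodo-6-methoxyphenyl trifluoromethanesulfonate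
Product: 4 ethyl 2-[5-(dimethoxymethyl)-3-methoxy-2-(trifluoromethanesulfonyloxy)phenyl]acetate
Conditions: BrZnCH2CO2Et (from BrCH2CO2Et, Zn, Me3SiCl cat., THF), Pd(P(t-Bu)3)2 (3 mol %), THF, 25 °C
Reagents that add atoms: ethyl bromoacetate (used as its bromozinc enolate), CCOC(=O)CBr
Why: Negishi-type coupling of a Reformatsky reagent (palladium-catalysed arylation of a zinc ester enolate); zerovalent palladium should insert into C–I far faster than into the hindered C–OTf, tri-tert-butylphosphine-ligated palladium being a poor catalyst for aryl triflates, and the neutral zinc enolate leaves triflate and acetal alone.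

Step 4
Reactants: 4 ethyl 2-[5-(dimethoxymethyl)-3-methoxy-2-(trifluoromethanesulfonyloxy)phenyl]acetate
Product: 6 2-[5-(dimethoxymethyl)-3-methoxy-2-(trifluoromethanesulfonyloxy)phenyl]acetic acid, via lithium carboxylate 5 (not isolated)
Conditions: LiOH·H2O, THF/H2O, 0 °C; then cold 0.5 M HCl to pH 4, immediate extraction
Reagents that add atoms: lithium hydroxide, [Li+].[OH-]
Why: Saponification of an unhindered arylacetic ester should be fast at 0 °C, whereas hydroxide attack at the sulfur of a triflate flanked by two ortho substituents is slow; brief cold acidification to pH 4 should be tolerated by the deactivated acetal.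

Step 5
Reactants: 6 2-[5-(dimethoxymethyl)-3-methoxy-2-(trifluoromethanesulfonyloxy)phenyl]acetic acid; 7 (S)-4-benzyl-1,3-oxazolidin-2-one
Product: 9 (4S)-4-benzyl-3-{2-[5-(dimethoxymethyl)-3-methoxy-2-(trifluoromethanesulfonyloxy)phenyl]acetyl}-1,3-oxazolidin-2-one, via mixed pivalic anhydride 8 (not isolated)
Conditions: PivCl, Et3N, THF, −20 °C; then 7, LiCl, 25 °C
Reagents that add atoms: pivaloyl chloride (its acyl group is carried by 8 only), CC(C)(C)C(=O)Cl
Why: N-acylation of the oxazolidinone through a mixed anhydride with LiCl/Et3N activation; this avoids an acid chloride (HCl would endanger the acetal) and butyllithium (which could attack the triflate), and the oxazolidinone should attack the less hindered arylacetyl carbonyl.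

Step 6
Reactants: 10 syringaldehyde (4-hydroxy-3,5-dimethoxybenzaldehyde)
Product: 11 3,5-dimethoxy-4-(methoxymethoxy)benzaldehyde
Conditions: MOMCl, i-Pr2NEt, CH2Cl2, 0 → 25 °C
Reagents that add atoms: chloromethyl methyl ether, COCCl
Why: O-alkylation of the phenol (Williamson type); the MOM ether is stable to boron enolates, hydride, carbonate base and hot pyridine and is removed by acid at the end.

Step 7
Reactants: 9 (4S)-4-benzyl-3-{2-[5-(dimethoxymethyl)-3-methoxy-2-(trifluoromethanesulfonyloxy)phenyl]acetyl}-1,3-oxazolidin-2-one; 11 3,5-dimethoxy-4-(methoxymethoxy)benzaldehyde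
Product: 14 (4S)-4-benzyl-3-{(2S,3S)-2-[5-(dimethoxymethyl)-3-methoxy-2-(trifluoromethanesulfonyloxy)phenyl]-3-[3,5-dimethoxy-4-(methoxymethoxy)phenyl]-3-hydroxypropanoyl}-1,3-oxazolidin-2-one, via Z-dibutylboron enolate 12 (not isolated), via dibutylboron aldolate 13 (not isolated)
Conditions: Bu2BOTf (1.05 equiv), i-Pr2NEt, CH2Cl2, −78 → 0 °C; 11, −78 → 0 °C; then pH 7 buffer, MeOH, 30% H2O2, 0 °C
Reagents that add atoms: dibutylboron triflate (its Bu2B group is carried by 12 and 13 only), CCCCB(CCCC)OS(=O)(=O)C(F)(F)F
Why: Evans syn-aldol reaction: soft enolisation gives the Z boron enolate, which should react through a chair Zimmerman–Traxler transition state on the face remote from the benzyl group of the auxiliary in its dipole-opposed rotamer, so the S auxiliary sets both stereocentres as the 2S,3S syn adduct. Near-stoichiometric Bu2BOTf in the presence of amine, together with the para-triflate deactivation, should keep the acetal and the MOM ether intact, and buffered peroxide frees the aldol from boron.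

Step 8
Reactants: 14 (4S)-4-benzyl-3-{(2S,3S)-2-[5-(dimethoxymethyl)-3-methoxy-2-(trifluoromethanesulfonyloxy)phenyl]-3-[3,5-dimethoxy-4-(methoxymethoxy)phenyl]-3-hydroxypropanoyl}-1,3-oxazolidin-2-one
Product: 15 (1S,2R)-2-[5-(dimethoxymethyl)-3-methoxy-2-(trifluoromethanesulfonyloxy)phenyl]-1-[3,5-dimethoxy-4-(methoxymethoxy)phenyl]propane-1,3-diol
Conditions: LiBH4, MeOH (1 equiv), THF, 0 °C
Reagents that add atoms: none
Why: Reductive removal of the auxiliary: hydride attacks the exocyclic imide carbonyl and gives the 1,3-diol without basic conditions that could epimerise the α-aryl centre or cause retro-aldol; aryl triflate, acetal and MOM ether are inert to borohydride, and the descriptor at the aryl-bearing carbon changes from S to R only through the change in CIP priorities.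

Step 9
Reactants: 15 (1S,2R)-2-[5-(dimethoxymethyl)-3-methoxy-2-(trifluoromethanesulfonyloxy)phenyl]-1-[3,5-dimethoxy-4-(methoxymethoxy)phenyl]propane-1,3-diol
Product: 16 (1S,2R)-2-[5-(dimethoxymethyl)-3-methoxy-2-(trifluoromethanesulfonyloxy)phenyl]-1-[3,5-dimethoxy-4-(methoxymethoxy)phenyl]-3-(trityloxy)propan-1-ol
Conditions: TrCl, Et3N, DMAP (cat.), CH2Cl2, 25 °C
Reagents that add atoms: trityl chloride, ClC(c1ccccc1)(c1ccccc1)c1ccccc1
Why: Tritylation is strongly selective for the primary hydroxyl and should leave the secondary benzylic hydroxyl free; the trityl ether is inert to base, cannot migrate to a neighbouring alkoxide and is cleaved by the same acid as the MOM group.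

Step 10
Reactants: 16 (1S,2R)-2-[5-(dimethoxymethyl)-3-methoxy-2-(trifluoromethanesulfonyloxy)phenyl]-1-[3,5-dimethoxy-4-(methoxymethoxy)phenyl]-3-(trityloxy)propan-1-ol
Product: 17 (2S,3R)-5-(dimethoxymethyl)-2-[3,5-dimethoxy-4-(methoxymethoxy)phenyl]-7-methoxy-3-[(trityloxy)methyl]-2,3-dihydro-1-benzofuran
Conditions: Pd(OAc)2 (5 mol %), 2-(di-tert-butylphosphino)-1,1'-binaphthyl (6 mol %), Cs2CO3 (1.5 equiv), toluene, 70 °C
Reagents that add atoms: none
Why: Pd(OAc)2 is reduced in the flask to a zerovalent palladium–phosphine species that inserts into the C7a–O bond of the triflate, giving an aryl complex of divalent palladium. Cs2CO3 deprotonates the coordinated C2 hydroxyl, the alkoxide displaces triflate on the metal, and C–O reductive elimination from the six-membered oxapalladacycle forms O1–C7a and returns zerovalent palladium. The closest known reaction type is the Buchwald–Hartwig-type intramolecular etherification of aryl halides and sulfonates with secondary alcohols. The dihydrofuran ring is closed in a formally 5-exo manner at the sp2 carbon C7a, by reductive elimination and not by nucleophilic substitution. No stereocentre is formed: the C2–O and C3–H bonds are never broken, so the 1S,2R syn diad of 16 should appear with retention as the 2S,3R trans ring of 17. The step needs reductive elimination to outrun β-hydride elimination of the benzylic alkoxide, which the bulky, electron-rich di-tert-butylbiarylphosphine and the rigid chelate favour. It needs site selectivity between the two oxygens, secured because the primary oxygen is a trityl ether that cannot migrate, and a single electrophilic site, secured because the triflate is the only C–X bond. The weak, poorly soluble base in toluene keeps free alkoxide low, which protects the triflate from S–O cleavage and leaves acetal and MOM ether untouched.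

Step 11
Reactants: 17 (2S,3R)-5-(dimethoxymethyl)-2-[3,5-dimethoxy-4-(methoxymethoxy)phenyl]-7-methoxy-3-[(trityloxy)methyl]-2,3-dihydro-1-benzofuran
Product: 18 (2S,3R)-2-[3,5-dimethoxy-4-(methoxymethoxy)phenyl]-7-methoxy-3-[(trityloxy)methyl]-2,3-dihydro-1-benzofuran-5-carbaldehyde
Conditions: PPTS (cat.), acetone/H2O, 25 °C
Reagents that add atoms: water, O
Why: Acid-catalysed acetal hydrolysis; the acetal carbon is now para to O1 and should ionise under buffered acid that leaves trityl ether, MOM ether and the C2–O1 bond untouched (17 is best handled on base-washed silica, and any early hydrolysis only anticipates this step).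

Step 12
Reactants: 18 (2S,3R)-2-[3,5-dimethoxy-4-(methoxymethoxy)phenyl]-7-methoxy-3-[(trityloxy)methyl]-2,3-dihydro-1-benzofuran-5-carbaldehyde; 19 malonic acid
Product: 21 (2E)-3-{(2S,3R)-2-[3,5-dimethoxy-4-(methoxymethoxy)phenyl]-7-methoxy-3-[(trityloxy)methyl]-2,3-dihydro-1-benzofuran-5-yl}prop-2-enoic acid, via arylidenemalonic acid 20 (not isolated)
Conditions: pyridine, piperidine (cat.), 80 °C
Reagents that add atoms: none
Why: Knoevenagel–Doebner condensation: amine-catalysed condensation gives the arylidenemalonic acid, which should decarboxylate in hot pyridine to the E cinnamic acid; the buffered medium is neither acidic enough to remove trityl or MOM nor basic enough to affect the protected phenylcoumaran.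

Step 13
Reactants: 21 (2E)-3-{(2S,3R)-2-[3,5-dimethoxy-4-(methoxymethoxy)phenyl]-7-methoxy-3-[(trityloxy)methyl]-2,3-dihydro-1-benzofuran-5-yl}prop-2-enoic acid
Product: 22 (2E)-3-[(2S,3R)-2-(4-hydroxy-3,5-dimethoxyphenyl)-3-(hydroxymethyl)-7-methoxy-2,3-dihydro-1-benzofuran-5-yl]prop-2-enoic acid
Conditions: 2 M HCl (aq), THF, 40 °C
Reagents that add atoms: none
Why: Acid hydrolysis should remove the trityl ether (trityl cation trapped by water) and the phenolic MOM acetal in one operation; alcohol-free aqueous THF avoids esterification of the acid, and the moderate acidity is chosen to stay below ionisation of the C2–O1 benzylic ether, which would in any case reclose to the more stable trans isomer with C3 unchanged.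

## Compound list

1 | 5-iodovanillin (4-hydroxy-3-iodo-5-methoxybenzaldehyde) | COc1cc(C=O)cc(I)c1O | starting material
2 | 4-formyl-2-iodo-6-methoxyphenyl trifluoromethanesulfonate | COc1cc(C=O)cc(I)c1OS(=O)(=O)C(F)(F)F | intermediate
3 | 4-(dimethoxymethyl)-2-iodo-6-methoxyphenyl trifluoromethanesulfonate | COc1cc(C(OC)OC)cc(I)c1OS(=O)(=O)C(F)(F)F | intermediate
4 | ethyl 2-[5-(dimethoxymethyl)-3-methoxy-2-(trifluoromethanesulfonyloxy)phenyl]acetate | CCOC(=O)Cc1cc(C(OC)OC)cc(OC)c1OS(=O)(=O)C(F)(F)F | intermediate
5 | lithium 2-[5-(dimethoxymethyl)-3-methoxy-2-(trifluoromethanesulfonyloxy)phenyl]acetate | [Li+].[O-]C(=O)Cc1cc(C(OC)OC)cc(OC)c1OS(=O)(=O)C(F)(F)F | intermediate (not isolated)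
6 | 2-[5-(dimethoxymethyl)-3-methoxy-2-(trifluoromethanesulfonyloxy)phenyl]acetic acid | OC(=O)Cc1cc(C(OC)OC)cc(OC)c1OS(=O)(=O)C(F)(F)F | intermediate
7 | (S)-4-benzyl-1,3-oxazolidin-2-one | O=C1N[C@@H](Cc2ccccc2)CO1 | starting material
8 | 2-[5-(dimethoxymethyl)-3-methoxy-2-(trifluoromethanesulfonyloxy)phenyl]acetic pivalic anhydride | CC(C)(C)C(=O)OC(=O)Cc1cc(C(OC)OC)cc(OC)c1OS(=O)(=O)C(F)(F)F | intermediate (not isolated)
9 | (4S)-4-benzyl-3-{2-[5-(dimethoxymethyl)-3-methoxy-2-(trifluoromethanesulfonyloxy)phenyl]acetyl}-1,3-oxazolidin-2-one | O=C(Cc1cc(C(OC)OC)cc(OC)c1OS(=O)(=O)C(F)(F)F)N1[C@@H](Cc2ccccc2)COC1=O | intermediate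
10 | syringaldehyde (4-hydroxy-3,5-dimethoxybenzaldehyde) | COc1cc(C=O)cc(OC)c1O | starting material
11 | 3,5-dimethoxy-4-(methoxymethoxy)benzaldehyde | COCOc1c(OC)cc(C=O)cc1OC | intermediate
12 | (4S)-4-benzyl-3-{(Z)-1-(dibutylboryloxy)-2-[5-(dimethoxymethyl)-3-methoxy-2-(trifluoromethanesulfonyloxy)phenyl]ethenyl}-1,3-oxazolidin-2-one | CCCCB(CCCC)O/C(=C\c1cc(C(OC)OC)cc(OC)c1OS(=O)(=O)C(F)(F)F)N1[C@@H](Cc2ccccc2)COC1=O | intermediate (not isolated)
13 | (4S)-4-benzyl-3-{(2S,3S)-3-(dibutylboryloxy)-2-[5-(dimethoxymethyl)-3-methoxy-2-(trifluoromethanesulfonyloxy)phenyl]-3-[3,5-dimethoxy-4-(methoxymethoxy)phenyl]propanoyl}-1,3-oxazolidin-2-one | COc1cc([C@H]([C@H](c2cc(C(OC)OC)cc(OC)c2OS(=O)(=O)C(F)(F)F)C(=O)N2[C@@H](Cc3ccccc3)COC2=O)OB(CCCC)CCCC)cc(OC)c1OCOC | intermediate (not isolated)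
14 | (4S)-4-benzyl-3-{(2S,3S)-2-[5-(dimethoxymethyl)-3-methoxy-2-(trifluoromethanesulfonyloxy)phenyl]-3-[3,5-dimethoxy-4-(methoxymethoxy)phenyl]-3-hydroxypropanoyl}-1,3-oxazolidin-2-one | COc1cc([C@H]([C@H](c2cc(C(OC)OC)cc(OC)c2OS(=O)(=O)C(F)(F)F)C(=O)N2[C@@H](Cc3ccccc3)COC2=O)O)cc(OC)c1OCOC | intermediate
15 | (1S,2R)-2-[5-(dimethoxymethyl)-3-methoxy-2-(trifluoromethanesulfonyloxy)phenyl]-1-[3,5-dimethoxy-4-(methoxymethoxy)phenyl]propane-1,3-diol | COc1cc([C@H]([C@H](c2cc(C(OC)OC)cc(OC)c2OS(=O)(=O)C(F)(F)F)CO)O)cc(OC)c1OCOC | intermediate
16 | (1S,2R)-2-[5-(dimethoxymethyl)-3-methoxy-2-(trifluoromethanesulfonyloxy)phenyl]-1-[3,5-dimethoxy-4-(methoxymethoxy)phenyl]-3-(trityloxy)propan-1-ol | COc1cc([C@H]([C@H](c2cc(C(OC)OC)cc(OC)c2OS(=O)(=O)C(F)(F)F)COC(c2ccccc2)(c2ccccc2)c2ccccc2)O)cc(OC)c1OCOC | intermediate (precursor of the key step)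
17 | (2S,3R)-5-(dimethoxymethyl)-2-[3,5-dimethoxy-4-(methoxymethoxy)phenyl]-7-methoxy-3-[(trityloxy)methyl]-2,3-dihydro-1-benzofuran | COc1cc([C@H]2Oc3c(OC)cc(C(OC)OC)cc3[C@@H]2COC(c2ccccc2)(c2ccccc2)c2ccccc2)cc(OC)c1OCOC | intermediate (product of the key step)
18 | (2S,3R)-2-[3,5-dimethoxy-4-(methoxymethoxy)phenyl]-7-methoxy-3-[(trityloxy)methyl]-2,3-dihydro-1-benzofuran-5-carbaldehyde | COc1cc([C@H]2Oc3c(OC)cc(C=O)cc3[C@@H]2COC(c2ccccc2)(c2ccccc2)c2ccccc2)cc(OC)c1OCOC | intermediate
19 | malonic acid | OC(=O)CC(=O)O | starting material
20 | 2-({(2S,3R)-2-[3,5-dimethoxy-4-(methoxymethoxy)phenyl]-7-methoxy-3-[(trityloxy)methyl]-2,3-dihydro-1-benzofuran-5-yl}methylidene)propanedioic acid | COc1cc([C@H]2Oc3c(OC)cc(C=C(C(=O)O)C(=O)O)cc3[C@@H]2COC(c2ccccc2)(c2ccccc2)c2ccccc2)cc(OC)c1OCOC | intermediate (not isolated)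
21 | (2E)-3-{(2S,3R)-2-[3,5-dimethoxy-4-(methoxymethoxy)phenyl]-7-methoxy-3-[(trityloxy)methyl]-2,3-dihydro-1-benzofuran-5-yl}prop-2-enoic acid | COc1cc([C@H]2Oc3c(OC)cc(/C=C/C(=O)O)cc3[C@@H]2COC(c2ccccc2)(c2ccccc2)c2ccccc2)cc(OC)c1OCOC | intermediate
22 | (2E)-3-[(2S,3R)-2-(4-hydroxy-3,5-dimethoxyphenyl)-3-(hydroxymethyl)-7-methoxy-2,3-dihydro-1-benzofuran-5-yl]prop-2-enoic acid | COc1cc([C@H]2Oc3c(OC)cc(/C=C/C(=O)O)cc3[C@@H]2CO)cc(OC)c1O | target

## Step count and least certain steps

Total: 13 steps. Longest linear sequence: 12 steps (from 1 to 22 through steps 1–5 and 7–13); step 6 is a one-step side branch.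

Step 10 (key step). The most likely failures are β-hydride elimination from the palladium-bound benzylic alkoxide (oxidation of the carbinol and reduction of the arene), base-induced S–O cleavage of the triflate, or slow insertion at the doubly ortho-substituted carbon. The fallback forms the other ring C–O bond by known chemistry.
- It sets out from 16: cleavage of the triflate with Et4NOH in aqueous dioxane should give the phenol (1S,2R)-2-[5-(dimethoxymethyl)-2-hydroxy-3-methoxyphenyl]-1-[3,5-dimethoxy-4-(methoxymethoxy)phenyl]-3-(trityloxy)propan-1-ol F1.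
- Treatment of F1 with 2 M aqueous HCl in THF should hydrolyse the acetal, trityl and MOM groups. The benzylic cation at C1, stabilised by ring B, would be captured by the ring A phenol, forming O1–C2 under control of the intact C3 centre. The expected product is the trans aldehyde (2S,3R)-2-(4-hydroxy-3,5-dimethoxyphenyl)-3-(hydroxymethyl)-7-methoxy-2,3-dihydro-1-benzofuran-5-carbaldehyde F2.
- Knoevenagel–Doebner condensation of F2 with 19 (pyridine, piperidine), through 2-{[(2S,3R)-2-(4-hydroxy-3,5-dimethoxyphenyl)-3-(hydroxymethyl)-7-methoxy-2,3-dihydro-1-benzofuran-5-yl]methylidene}propanedioic acid F3, comes back to the route at 22.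

Step 3. The most likely failures are competing insertion into the C–OTf bond, self-condensation or slow transmetalation of the zinc enolate, and protodeiodination. The fallback builds the chain by allylation and oxidative cleavage.
- It sets out from 3: Stille coupling with Bu3SnCH2CH=CH2 and Pd(PPh3)4 in toluene, without chloride additive so that the triflate stays inert, should give 2-allyl-4-(dimethoxymethyl)-6-methoxyphenyl trifluoromethanesulfonate F4.
- Lemieux–Johnson cleavage (OsO4 cat., NaIO4, 2,6-lutidine, dioxane/H2O) should give 4-(dimethoxymethyl)-2-methoxy-6-(2-oxoethyl)phenyl trifluoromethanesulfonate F5.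
- Pinnick oxidation (NaClO2, NaH2PO4, 2-methyl-2-butene, t-BuOH/H2O) returns to the route at 6.

Step 4. The most likely failure is loss of the triflate by hydroxide attack at sulfur before the ester is consumed, or acetal hydrolysis during acidification. The fallback unmasks the acid by hydrogenolysis instead of hydrolysis.
- It sets out from 3: the coupling of step 3 is run with BrZnCH2CO2Bn (from benzyl bromoacetate and Zn) to give benzyl 2-[5-(dimethoxymethyl)-3-methoxy-2-(trifluoromethanesulfonyloxy)phenyl]acetate F6.
- Neutral hydrogenolysis (H2, Pd/C, palladium metal on carbon, EtOAc, 25 °C) returns to the route at 6.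

Step 7. The most likely failures are slow addition of the hindered enolate to the electron-rich aldehyde, retro-aldol cleavage during work-up, erosion of syn selectivity, or Lewis-acid activation of the acetal by the boron triflate. The fallback uses a titanium enolate of a different auxiliary.
- It sets out from 6: coupling with (4S)-4-benzyl-1,3-thiazolidine-2-thione (EDC·HCl, DMAP, CH2Cl2) should give (4S)-4-benzyl-3-{2-[5-(dimethoxymethyl)-3-methoxy-2-(trifluoromethanesulfonyloxy)phenyl]acetyl}-1,3-thiazolidine-2-thione F7.
- Enolisation with TiCl4, i-Pr2NEt and N-methyl-2-pyrrolidinone in CH2Cl2 at 0 °C and addition of 11 should give, with the same syn sense, (4S)-4-benzyl-3-{(2S,3S)-2-[5-(dimethoxymethyl)-3-methoxy-2-(trifluoromethanesulfonyloxy)phenyl]-3-[3,5-dimethoxy-4-(methoxymethoxy)phenyl]-3-hydroxypropanoyl}-1,3-thiazolidine-2-thione F8. Chlorotitanium enolates add to acetals only when a further Lewis acid is supplied, so the acetal should survive.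
- Reductive removal of the auxiliary with NaBH4 in THF/EtOH returns to the route at 15.

## Further compounds

F1 | step 10 | (1S,2R)-2-[5-(dimethoxymethyl)-2-hydroxy-3-methoxyphenyl]-1-[3,5-dimethoxy-4-(methoxymethoxy)phenyl]-3-(trityloxy)propan-1-ol | COc1cc([C@H]([C@H](c2cc(C(OC)OC)cc(OC)c2O)COC(c2ccccc2)(c2ccccc2)c2ccccc2)O)cc(OC)c1OCOC
F2 | step 10 | (2S,3R)-2-(4-hydroxy-3,5-dimethoxyphenyl)-3-(hydroxymethyl)-7-methoxy-2,3-dihydro-1-benzofuran-5-carbaldehyde | COc1cc([C@H]2Oc3c(OC)cc(C=O)cc3[C@@H]2CO)cc(OC)c1O
F3 | step 10 | 2-{[(2S,3R)-2-(4-hydroxy-3,5-dimethoxyphenyl)-3-(hydroxymethyl)-7-methoxy-2,3-dihydro-1-benzofuran-5-yl]methylidene}propanedioic acid | COc1cc([C@H]2Oc3c(OC)cc(C=C(C(=O)O)C(=O)O)cc3[C@@H]2CO)cc(OC)c1O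
F4 | step 3 | 2-allyl-4-(dimethoxymethyl)-6-methoxyphenyl trifluoromethanesulfonate | C=CCc1cc(C(OC)OC)cc(OC)c1OS(=O)(=O)C(F)(F)F
F5 | step 3 | 4-(dimethoxymethyl)-2-methoxy-6-(2-oxoethyl)phenyl trifluoromethanesulfonate | O=CCc1cc(C(OC)OC)cc(OC)c1OS(=O)(=O)C(F)(F)F
F6 | step 4 | benzyl 2-[5-(dimethoxymethyl)-3-methoxy-2-(trifluoromethanesulfonyloxy)phenyl]acetate | O=C(Cc1cc(C(OC)OC)cc(OC)c1OS(=O)(=O)C(F)(F)F)OCc1ccccc1
F7 | step 7 | (4S)-4-benzyl-3-{2-[5-(dimethoxymethyl)-3-methoxy-2-(trifluoromethanesulfonyloxy)phenyl]acetyl}-1,3-thiazolidine-2-thione | O=C(Cc1cc(C(OC)OC)cc(OC)c1OS(=O)(=O)C(F)(F)F)N1[C@@H](Cc2ccccc2)CSC1=S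
F8 | step 7 | (4S)-4-benzyl-3-{(2S,3S)-2-[5-(dimethoxymethyl)-3-methoxy-2-(trifluoromethanesulfonyloxy)phenyl]-3-[3,5-dimethoxy-4-(methoxymethoxy)phenyl]-3-hydroxypropanoyl}-1,3-thiazolidine-2-thione | COc1cc([C@H]([C@H](c2cc(C(OC)OC)cc(OC)c2OS(=O)(=O)C(F)(F)F)C(=O)N2[C@@H](Cc3ccccc3)CSC2=S)O)cc(OC)c1OCOC
A1 | alternative 1 | (4R,5S)-5-[4-(tert-butyldimethylsilyloxy)-3,5-dimethoxyphenyl]-4-[(tert-butyldimethylsilyloxy)methyl]dihydrofuran-2(3H)-one | COc1cc([C@H]2OC(=O)C[C@@H]2CO[Si](C)(C)C(C)(C)C)cc(OC)c1O[Si](C)(C)C(C)(C)C
A2 | alternative 1 | (2S,3R)-5-(tert-butyldimethylsilyloxy)-2-[4-(tert-butyldimethylsilyloxy)-3,5-dimethoxyphenyl]-3-[(tert-butyldimethylsilyloxy)methyl]-2,3-dihydrofuran | COc1cc([C@H]2OC(O[Si](C)(C)C(C)(C)C)=C[C@@H]2CO[Si](C)(C)C(C)(C)C)cc(OC)c1O[Si](C)(C)C(C)(C)C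
A3 | alternative 1 | methyl 3-methoxy-2-oxo-2H-pyran-5-carboxylate | COC(=O)C1=COC(=O)C(OC)=C1
A4 | alternative 1 | methyl (2S,3R)-2-[4-(tert-butyldimethylsilyloxy)-3,5-dimethoxyphenyl]-3-[(tert-butyldimethylsilyloxy)methyl]-7-methoxy-2,3-dihydro-1-benzofuran-5-carboxylate | COc1cc([C@H]2Oc3c(OC)cc(C(=O)OC)cc3[C@@H]2CO[Si](C)(C)C(C)(C)C)cc(OC)c1O[Si](C)(C)C(C)(C)C
A5 | alternative 2 | methyl (2E)-3-{4-hydroxy-3-[(2R)-1-hydroxy-3-(4-hydroxy-3,5-dimethoxyphenyl)propan-2-yl]-5-methoxyphenyl}prop-2-enoate | COc1cc(C[C@@H](CO)c2cc(/C=C/C(=O)OC)cc(OC)c2O)cc(OC)c1O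
A6 | alternative 2 | methyl (2E)-3-{3-[(2R)-1-(3,5-dimethoxy-4-oxocyclohexa-2,5-dien-1-ylidene)-3-hydroxypropan-2-yl]-4-hydroxy-5-methoxyphenyl}prop-2-enoate | COC1=CC(=C[C@@H](CO)c2cc(/C=C/C(=O)OC)cc(OC)c2O)C=C(OC)C1=O
A7 | alternative 2 | methyl (2E)-3-[(2S,3R)-2-(4-hydroxy-3,5-dimethoxyphenyl)-3-(hydroxymethyl)-7-methoxy-2,3-dihydro-1-benzofuran-5-yl]prop-2-enoate | COc1cc([C@H]2Oc3c(OC)cc(/C=C/C(=O)OC)cc3[C@@H]2CO)cc(OC)c1O
A8 | alternative 3 | 4-[(2S)-6-bromo-8-methoxy-4-oxo-3,4-dihydro-2H-chromen-2-yl]-2,6-dimethoxyphenyl 2,2-dimethylpropanoate | COc1cc([C@@H]2CC(=O)c3cc(Br)cc(OC)c3O2)cc(OC)c1OC(=O)C(C)(C)C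
A9 | alternative 3 | methyl (2S,3S)-5-bromo-2-[3,5-dimethoxy-4-(pivaloyloxy)phenyl]-7-methoxy-2,3-dihydro-1-benzofuran-3-carboxylate | COc1cc([C@H]2Oc3c(OC)cc(Br)cc3[C@@H]2C(=O)OC)cc(OC)c1OC(=O)C(C)(C)C
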